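**Retrosynthetic overview**
1. Feature: every carbon of ring B is substituted except C4'. C5' (OH) and C6' (prenyl) are the carboxyl carbon and α-carbon of 5-methylhex-4-enoic acid. C1' (aroyl), C2' (CHO), C3' (OH) and C4' (H) are C6, C5, C4 and C3 of a 4-oxygenated 2-pyrone-5-carboxylate.
2. Key disconnection: C1'–C6' and C4'–C5' are made together by inverse-demand [4+2] addition of the acid's bis(silyl) ketene acetal to a 6-aroyl-2-pyrone. Loss of CO2 and Me3SiOH then aromatises ring B.
3. Pyrone: dimethyl 3-oxoglutarate is C-acylated by the ring-A arylglyoxylyl chloride and lactonised. The glyoxylate comes from ortho-lithiated 3,5-dimethoxytoluene and dimethyl oxalate. Bromine enters only afterwards, because a C–Br bond would not survive n-BuLi, and goes ortho to the phenol freed by BCl3.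
4. Endgame: cap C5'–OH, reduce ester and ketone, oxidise both alcohols in one Swern operation, remove three MOM groups.
5. Ring order: ring A is bought, the pyrone ring is made in step 7 and sacrificed, and ring B is made in step 10.

Key step: step 10

Remark: 3,5-dimethoxytoluene (orcinol dimethyl ether) and 5-methylhex-4-enoic acid are taken as purchasable. Primed locants count ring B from the carbon bound to the ketone (C2' carries the formyl group). Ring-A locants count from its carbon bound to the carbonyl chain.

Step 1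
Reactants: 1 3,5-dimethoxytoluene; 2 dimethyl oxalate
Product: 4 methyl 2-(2,6-dimethoxy-4-methylphenyl)-2-oxoacetate, via aryllithium 3 (not isolated)
Conditions: n-BuLi (1.1 equiv), THF, 0 °C to rt; cannulated into 2 (3 equiv), THF, −78 °C; 1 M HCl quench
Reagents that add atoms: n-butyllithium, [Li]CCCC (lithium, held in 3 only)
Why: Directed ortho-metalation removes the one C–H flanked by both methoxy groups, and inverse addition of the hindered aryllithium to excess oxalate (acyl substitution) should stop at the α-keto ester.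

Step 2
Reactants: 4 methyl 2-(2,6-dimethoxy-4-methylphenyl)-2-oxoacetate
Product: 5 methyl 2-(2-hydroxy-6-methoxy-4-methylphenyl)-2-oxoacetate
Conditions: BCl3 (1.1 equiv), CH2Cl2, −78 to 0 °C; H2O
Reagents that add atoms: none
Why: In this chelation-assisted Lewis-acid cleavage of an aryl methyl ether ortho to a ketone, the two methoxy groups are equivalent so only one phenol can form, and the boron chelate ties up the carbonyl and thereby spares the second ether.

Step 3
Reactants: 5 methyl 2-(2-hydroxy-6-methoxy-4-methylphenyl)-2-oxoacetate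
Product: 6 methyl 2-(3-bromo-2-hydroxy-6-methoxy-4-methylphenyl)-2-oxoacetate
Conditions: NBS (1.0 equiv), i-Pr2NH (10 mol %), CH2Cl2, −20 °C to rt, dark
Reagents that add atoms: N-bromosuccinimide, O=C1CCC(=O)N1Br
Why: In this electrophilic aromatic bromination (amine-mediated ortho-bromination of a phenol), C3 and C5 are both activated by the two oxygens, but C3 is ortho to the chelated OH and para to OMe, whereas C5 is screened by the methoxy methyl group that the acyl chain pushes towards it, the same preference that directs halogen to C3 of 2-hydroxy-4,6-dimethoxyacetophenone.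

Step 4
Reactants: 6 methyl 2-(3-bromo-2-hydroxy-6-methoxy-4-methylphenyl)-2-oxoacetate
Product: 7 methyl 2-[3-bromo-6-methoxy-2-(methoxymethoxy)-4-methylphenyl]-2-oxoacetate
Conditions: MOMCl (2 equiv), i-Pr2NEt (3 equiv), CH2Cl2, 0 to 40 °C
Reagents that add atoms: chloromethyl methyl ether, COCCl
Why: Williamson-type O-alkylation of the acidic ortho-bromo, ortho-acyl phenol with a very reactive α-chloro ether should proceed despite the flanking groups, and the keto ester has no enolisable hydrogen.

Step 5
Reactants: 7 methyl 2-[3-bromo-6-methoxy-2-(methoxymethoxy)-4-methylphenyl]-2-oxoacetate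
Product: 8 2-[3-bromo-6-methoxy-2-(methoxymethoxy)-4-methylphenyl]-2-oxoacetic acid
Conditions: LiOH·H2O (1.5 equiv), THF/H2O, 0 °C; cold 0.5 M HCl to pH 3
Reagents that add atoms: lithium hydroxide, [Li+].[OH-]
Why: Saponification of an α-keto ester is fast at 0 °C because the neighbouring ketone activates the ester carbonyl, and a brief cold acidification leaves the aryl MOM ether intact.

Step 6
Reactants: 8 2-[3-bromo-6-methoxy-2-(methoxymethoxy)-4-methylphenyl]-2-oxoacetic acid; 9 dimethyl 3-oxopentanedioate (dimethyl 3-oxoglutarate)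
Product: 12 dimethyl 2-{2-[3-bromo-6-methoxy-2-(methoxymethoxy)-4-methylphenyl]-2-oxoacetyl}-3-oxopentanedioate, via acid chloride 10 (not isolated), via magnesium enolate 11 (not isolated)
Conditions: 8, 1-chloro-N,N,2-trimethylprop-1-en-1-amine (1.1 equiv), CH2Cl2, 0 °C; added to 9 (1.2 equiv), MgCl2 (1.2 equiv), pyridine (2.5 equiv), CH2Cl2, 0 °C to rt; cold dilute HCl wash
Reagents that add atoms: 1-chloro-N,N,2-trimethylprop-1-en-1-amine, CC(C)=C(Cl)N(C)C (chlorine, held in 10 only); magnesium dichloride, [Mg+2].[Cl-].[Cl-] (MgCl unit, held in 11 only)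
Why: The α-chloroenamine makes the acid chloride without liberating HCl and so spares the MOM ether, and soft enolisation with MgCl2/pyridine gives a chelated enolate that undergoes C-acylation (Claisen-type acylation of a magnesium β-keto ester enolate) at the open acyl chloride carbonyl rather than at the di-ortho-substituted aryl ketone.

Step 7
Reactants: 12 dimethyl 2-{2-[3-bromo-6-methoxy-2-(methoxymethoxy)-4-methylphenyl]-2-oxoacetyl}-3-oxopentanedioate
Product: 13 methyl 6-[3-bromo-6-methoxy-2-(methoxymethoxy)-4-methylbenzoyl]-4-hydroxy-2-oxo-2H-pyran-5-carboxylate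
Conditions: DBU (1.5 equiv), PhMe, rt to 40 °C; cold dilute HCl wash
Reagents that add atoms: none
Why: In this base-induced lactonisation (the usual closure of a 3,5-dioxo ester to a 4-hydroxy-2-pyrone), the enol oxygen of the newly introduced carbonyl attacks the remote ester to form the six-membered ring, methanol is lost irreversibly, and aldol closure onto the aryl ketone is blocked by its two ortho substituents.

Step 8
Reactants: 13 methyl 6-[3-bromo-6-methoxy-2-(methoxymethoxy)-4-methylbenzoyl]-4-hydroxy-2-oxo-2H-pyran-5-carboxylate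
Product: 14 methyl 6-[3-bromo-6-methoxy-2-(methoxymethoxy)-4-methylbenzoyl]-4-(methoxymethoxy)-2-oxo-2H-pyran-5-carboxylate
Conditions: MOMCl (1.5 equiv), i-Pr2NEt (2 equiv), CH2Cl2, 0 °C
Reagents that add atoms: chloromethyl methyl ether, COCCl
Why: O-alkylation of the vinylogous acid with a hard electrophile under amine base should go to the 4-oxygen and keep the 2-pyrone conjugation, as in the standard etherification of 4-hydroxy-2-pyrones.

Step 9
Reactants: 15 5-methylhex-4-enoic acid
Product: 17 1,1-bis(trimethylsilyloxy)-5-methylhexa-1,4-diene, via dilithium enediolate 16 (not isolated)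
Conditions: LDA (LiN(i-Pr)2, 2.2 equiv), THF, −78 to 0 °C; TMSCl (2.5 equiv), −78 °C to rt; pentane, filtration, distillation
Reagents that add atoms: chlorotrimethylsilane, C[Si](C)(C)Cl; lithium diisopropylamide, [Li]N(C(C)C)C(C)C (lithium, held in 16 only)
Why: Double deprotonation of the acid and O,O-disilylation of the enediolate is the standard route to ketene bis(silyl) acetals, α-monoalkyl enediolates silylate on oxygen, and the remote trisubstituted alkene is inert.

Step 10
Reactants: 14 methyl 6-[3-bromo-6-methoxy-2-(methoxymethoxy)-4-methylbenzoyl]-4-(methoxymethoxy)-2-oxo-2H-pyran-5-carboxylate; 17 1,1-bis(trimethylsilyloxy)-5-methylhexa-1,4-diene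
Product: 21 methyl 2-[3-bromo-6-methoxy-2-(methoxymethoxy)-4-methylbenzoyl]-4-hydroxy-6-(methoxymethoxy)-3-(3-methylbut-2-en-1-yl)benzoate, via bridged lactone 18 (not isolated), via cyclohexadiene 19 (not isolated), via aryl silyl ether 20 (not isolated)
Conditions: 17 (3 equiv), PhMe, 120 °C, sealed tube; then 10% aq. citric acid, THF, rt
Reagents that add atoms: none
Why: The prenyl-bearing carbon of the ketene acetal (C6') carries the large HOMO coefficient and pyrone C6 (C1'), which is β to the 5-ester and δ to the lactone carbonyl, carries the large LUMO coefficient, so this bond leads, and the acetal carbon (C5') then closes onto C3 (C4') either in the same asynchronous [4+2] event or by capture of the silyloxycarbenium ion by the dienolate. The closest known reaction type is the inverse-electron-demand Diels–Alder reaction of 2-pyrone carboxylates with ketene acetals, which ends in oxygenated benzoates after loss of CO2 and of one acetal oxygen. Ring B is closed by this intermolecular [4+2] cycloaddition as the six-membered carbocycle inside 18, cycloreversion of 18 expels CO2 to give 19, 1,2-elimination of Me3SiOH across C5'–C6' gives arene 20, and the mild acid work-up removes its silyl group. The sp3 centres of 18 and 19 are transient, so endo/exo approach and acetal geometry do not matter and no stereocentre remains. The step needs regioselectivity (C6' to C1', not to C4') and chemoselectivity (pyrone ring rather than ketone): the 4-OMOM donor makes C3 the electron-rich diene terminus and so reinforces the polarisation set by the ester, while the aroyl carbonyl is twisted out of conjugation and shielded by the OMe and OMOM groups of ring A. Two silyl groups on the acetal ensure that C5' ends as a free phenol whichever oxygen leaves.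

Step 11
Reactants: 21 methyl 2-[3-bromo-6-methoxy-2-(methoxymethoxy)-4-methylbenzoyl]-4-hydroxy-6-(methoxymethoxy)-3-(3-methylbut-2-en-1-yl)benzoate
Product: 22 methyl 2-[3-bromo-6-methoxy-2-(methoxymethoxy)-4-methylbenzoyl]-4,6-bis(methoxymethoxy)-3-(3-methylbut-2-en-1-yl)benzoate
Conditions: MOMCl (1.5 equiv), i-Pr2NEt (2 equiv), CH2Cl2, 0 °C to rt
Reagents that add atoms: chloromethyl methyl ether, COCCl
Why: Williamson-type MOM ether formation caps the phenol para to the ester carbon, so the benzylic alcohol made next cannot form a para-quinone methide and the later oxidation meets no free phenol.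

Step 12
Reactants: 22 methyl 2-[3-bromo-6-methoxy-2-(methoxymethoxy)-4-methylbenzoyl]-4,6-bis(methoxymethoxy)-3-(3-methylbut-2-en-1-yl)benzoate
Product: 23 [3-bromo-6-methoxy-2-(methoxymethoxy)-4-methylphenyl][2-(hydroxymethyl)-3,5-bis(methoxymethoxy)-6-(3-methylbut-2-en-1-yl)phenyl]methanol (racemic)
Conditions: LiAlH4 (3 equiv), THF, 0 °C to rt; H2O, 15% aq. NaOH, H2O
Reagents that add atoms: none
Why: Hydride reduction with LiAlH4 takes both carbonyl groups to alcohols in whichever order they react, leaves the aryl bromide, MOM ethers and alkene untouched at these temperatures, and forms the carbinol centre as a racemate that step 13 erases.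

Step 13
Reactants: 23 [3-bromo-6-methoxy-2-(methoxymethoxy)-4-methylphenyl][2-(hydroxymethyl)-3,5-bis(methoxymethoxy)-6-(3-methylbut-2-en-1-yl)phenyl]methanol
Product: 25 2-[3-bromo-6-methoxy-2-(methoxymethoxy)-4-methylbenzoyl]-4,6-bis(methoxymethoxy)-3-(3-methylbut-2-en-1-yl)benzaldehyde, via bis(alkoxysulfonium) salt 24 (not isolated)
Conditions: (COCl)2 (6 equiv), DMSO (12 equiv), CH2Cl2, −78 °C; 23, −78 °C, 1 h; Et3N (20 equiv), −78 to 0 °C
Reagents that add atoms: dimethyl sulfoxide, CS(C)=O (Me2S units, held in 24 only)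
Why: In the Swern oxidation both hydroxyl groups become alkoxysulfonium ions before any base is present, so no hydroxy aldehyde exists that could close to a lactol and be over-oxidised to the phthalide, which is why this method is used for 1,2-benzenedimethanols.

Step 14
Reactants: 25 2-[3-bromo-6-methoxy-2-(methoxymethoxy)-4-methylbenzoyl]-4,6-bis(methoxymethoxy)-3-(3-methylbut-2-en-1-yl)benzaldehyde
Product: 26 Pestalone B, 2-(3-bromo-2-hydroxy-6-methoxy-4-methylbenzoyl)-4,6-dihydroxy-3-(3-methylbut-2-en-1-yl)benzaldehyde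
Conditions: HCl (1.25 M in MeOH), rt to 40 °C; H2O, EtOAc, no basic wash
Reagents that add atoms: none
Why: Acid-catalysed acetal exchange removes all three MOM groups (two are ortho to a carbonyl and labile), methanol traps the CH2 unit away from the resorcinol ring, these conditions routinely free ortho-prenylphenols without chroman formation, and base is avoided because the keto aldehyde can isomerise to a lactone by an intramolecular Cannizzaro–Tishchenko path.

**Compound list**
1 | 3,5-dimethoxytoluene | COc1cc(C)cc(OC)c1 | starting material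
2 | dimethyl oxalate | COC(=O)C(=O)OC | starting material
3 | (2,6-dimethoxy-4-methylphenyl)lithium | [Li]c1c(OC)cc(C)cc1OC | intermediate
4 | methyl 2-(2,6-dimethoxy-4-methylphenyl)-2-oxoacetate | COC(=O)C(=O)c1c(OC)cc(C)cc1OC | intermediate
5 | methyl 2-(2-hydroxy-6-methoxy-4-methylphenyl)-2-oxoacetate | COC(=O)C(=O)c1c(O)cc(C)cc1OC | intermediate
6 | methyl 2-(3-bromo-2-hydroxy-6-methoxy-4-methylphenyl)-2-oxoacetate | COC(=O)C(=O)c1c(O)c(Br)c(C)cc1OC | intermediate
7 | methyl 2-[3-bromo-6-methoxy-2-(methoxymethoxy)-4-methylphenyl]-2-oxoacetate | COC(=O)C(=O)c1c(OCOC)c(Br)c(C)cc1OC | intermediate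
8 | 2-[3-bromo-6-methoxy-2-(methoxymethoxy)-4-methylphenyl]-2-oxoacetic acid | OC(=O)C(=O)c1c(OCOC)c(Br)c(C)cc1OC | intermediate
9 | dimethyl 3-oxopentanedioate | COC(=O)CC(=O)CC(=O)OC | starting material
10 | 2-[3-bromo-6-methoxy-2-(methoxymethoxy)-4-methylphenyl]-2-oxoacetyl chloride | ClC(=O)C(=O)c1c(OCOC)c(Br)c(C)cc1OC | intermediate
11 | chloromagnesium enolate of dimethyl 3-oxopentanedioate | COC(=O)CC(O[Mg]Cl)=CC(=O)OC | intermediate
12 | dimethyl 2-{2-[3-bromo-6-methoxy-2-(methoxymethoxy)-4-methylphenyl]-2-oxoacetyl}-3-oxopentanedioate (drawn as the keto form) | COC(=O)CC(=O)C(C(=O)OC)C(=O)C(=O)c1c(OCOC)c(Br)c(C)cc1OC | intermediate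
13 | methyl 6-[3-bromo-6-methoxy-2-(methoxymethoxy)-4-methylbenzoyl]-4-hydroxy-2-oxo-2H-pyran-5-carboxylate | O=C1C=C(O)C(C(=O)OC)=C(C(=O)c2c(OC)cc(C)c(Br)c2OCOC)O1 | intermediate
14 | methyl 6-[3-bromo-6-methoxy-2-(methoxymethoxy)-4-methylbenzoyl]-4-(methoxymethoxy)-2-oxo-2H-pyran-5-carboxylate | O=C1C=C(OCOC)C(C(=O)OC)=C(C(=O)c2c(OC)cc(C)c(Br)c2OCOC)O1 | intermediate
15 | 5-methylhex-4-enoic acid | CC(C)=CCCC(=O)O | starting material
16 | dilithium enediolate of 5-methylhex-4-enoic acid | [Li]OC(O[Li])=CCC=C(C)C | intermediate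
17 | 1,1-bis(trimethylsilyloxy)-5-methylhexa-1,4-diene | C[Si](C)(C)OC(O[Si](C)(C)C)=CCC=C(C)C | intermediate
18 | methyl 1-aroyl-5-(methoxymethoxy)-7-(3-methylbut-2-en-1-yl)-3-oxo-8,8-bis(trimethylsilyloxy)-2-oxabicyclo[2.2.2]oct-5-ene-6-carboxylate (aroyl = ring-A benzoyl of 14; transient mixture of diastereomers) | O=C1OC2(C(=O)c3c(OC)cc(C)c(Br)c3OCOC)C(CC=C(C)C)C(O[Si](C)(C)C)(O[Si](C)(C)C)C1C(OCOC)=C2C(=O)OC | intermediate
19 | methyl 2-aroyl-6-(methoxymethoxy)-3-(3-methylbut-2-en-1-yl)-4,4-bis(trimethylsilyloxy)cyclohexa-1,5-diene-1-carboxylate (aroyl as in 14; racemic, transient) | COC(=O)C1=C(C(=O)c2c(OC)cc(C)c(Br)c2OCOC)C(CC=C(C)C)C(O[Si](C)(C)C)(O[Si](C)(C)C)C=C1OCOC | intermediate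
20 | methyl 2-[3-bromo-6-methoxy-2-(methoxymethoxy)-4-methylbenzoyl]-6-(methoxymethoxy)-3-(3-methylbut-2-en-1-yl)-4-(trimethylsilyloxy)benzoate | COC(=O)c1c(OCOC)cc(O[Si](C)(C)C)c(CC=C(C)C)c1C(=O)c1c(OC)cc(C)c(Br)c1OCOC | intermediate
21 | methyl 2-[3-bromo-6-methoxy-2-(methoxymethoxy)-4-methylbenzoyl]-4-hydroxy-6-(methoxymethoxy)-3-(3-methylbut-2-en-1-yl)benzoate | COC(=O)c1c(OCOC)cc(O)c(CC=C(C)C)c1C(=O)c1c(OC)cc(C)c(Br)c1OCOC | intermediate
22 | methyl 2-[3-bromo-6-methoxy-2-(methoxymethoxy)-4-methylbenzoyl]-4,6-bis(methoxymethoxy)-3-(3-methylbut-2-en-1-yl)benzoate | COC(=O)c1c(OCOC)cc(OCOC)c(CC=C(C)C)c1C(=O)c1c(OC)cc(C)c(Br)c1OCOC | intermediate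
23 | [3-bromo-6-methoxy-2-(methoxymethoxy)-4-methylphenyl][2-(hydroxymethyl)-3,5-bis(methoxymethoxy)-6-(3-methylbut-2-en-1-yl)phenyl]methanol (racemic) | OCc1c(OCOC)cc(OCOC)c(CC=C(C)C)c1C(O)c1c(OC)cc(C)c(Br)c1OCOC | intermediate
24 | bis(dimethylalkoxysulfonium) dichloride of 23 | C[S+](C)OCc1c(OCOC)cc(OCOC)c(CC=C(C)C)c1C(O[S+](C)C)c1c(OC)cc(C)c(Br)c1OCOC.[Cl-].[Cl-] | intermediate
25 | 2-[3-bromo-6-methoxy-2-(methoxymethoxy)-4-methylbenzoyl]-4,6-bis(methoxymethoxy)-3-(3-methylbut-2-en-1-yl)benzaldehyde | O=Cc1c(OCOC)cc(OCOC)c(CC=C(C)C)c1C(=O)c1c(OC)cc(C)c(Br)c1OCOC | intermediate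
26 | Pestalone B | COc1cc(C)c(Br)c(O)c1C(=O)c1c(C=O)c(O)cc(O)c1CC=C(C)C | target

**Total step count:** 14. **Longest linear sequence:** 13 (steps 1–8 and 10–14; step 9 is a one-step side branch).

**Steps most likely to fail**

Step 10. The diene is fully substituted at C6 and carries a donor at C4, so cycloaddition may be slower than thermal decay of the ketene acetal. After the first C–C bond forms, silyl migration to the dienolate may also outrun closure of the second bond.
- The fallback keeps pyrone 14 but replaces the ketene acetal with an electron-rich alkyne. Its attacking carbon is sterically slim, and its adduct aromatises by loss of CO2 alone, with no elimination.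
- Prenyl bromide and ethynylmagnesium bromide (HC≡CMgBr, catalytic CuCl, THF) give 5-methylhex-4-en-1-yne F1.
- Lithiation with n-BuLi, oxygenation with lithium tert-butyl peroxide (t-BuOOLi) and trapping of the ynolate with TIPSOTf give triisopropyl[(5-methylhex-4-en-1-yn-1-yl)oxy]silane F2.
- Heating F2 with 14 in toluene follows the known reaction of electron-poor 2-pyrones with ynamines and alkynyl ethers, with the same polarity match. It should give methyl 2-[3-bromo-6-methoxy-2-(methoxymethoxy)-4-methylbenzoyl]-6-(methoxymethoxy)-3-(3-methylbut-2-en-1-yl)-4-(triisopropylsilyloxy)benzoate F3.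
- TBAF buffered with AcOH then returns to the route at 21.

Step 6. The aroylformyl chloride may lose CO, and the enolate may be acylated on oxygen or may add to the keto carbonyl. The fallback sets out from 8 and reverses the order in which the two C–C bonds to the central carbon are made.
- CDI converts 8 into 1-[3-bromo-6-methoxy-2-(methoxymethoxy)-4-methylphenyl]-2-(1H-imidazol-1-yl)ethane-1,2-dione F4.
- Potassium methyl malonate (KO2CCH2CO2Me), MgCl2 and Et3N in MeCN (Masamune–Brooks decarboxylative Claisen condensation) give methyl 4-[3-bromo-6-methoxy-2-(methoxymethoxy)-4-methylphenyl]-3,4-dioxobutanoate F5.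
- C-acylation of F5 with commercial methyl malonyl chloride under MgCl2/pyridine comes back to the route at 12. The sensitive α-keto acyl chloride is never made.

Step 13. The activated, electron-rich benzhydrol may ionise and be captured by the neighbouring oxygen. Oxidation may also run stepwise through lactol closure and over-oxidation. The fallback sets out from 23 and oxidises the two alcohols one at a time.
- TBSCl/imidazole silylates only the primary alcohol and gives the mono(tert-butyldimethylsilyl) ether of diol 23 F6.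
- Dess–Martin periodinane buffered with NaHCO3 gives the silyloxymethyl benzophenone F7.
- TBAF/AcOH gives the hydroxymethyl benzophenone F8. Its cyclic hemiketal form cannot be oxidised and drains through the open form.
- Dess–Martin periodinane or MnO2 then leads back to 25.

**Further compounds**
F1 | step 10 | 5-methylhex-4-en-1-yne | C#CCC=C(C)C
F2 | step 10 | triisopropyl[(5-methylhex-4-en-1-yn-1-yl)oxy]silane | CC(C)=CCC#CO[Si](C(C)C)(C(C)C)C(C)C
F3 | step 10 | methyl 2-[3-bromo-6-methoxy-2-(methoxymethoxy)-4-methylbenzoyl]-6-(methoxymethoxy)-3-(3-methylbut-2-en-1-yl)-4-(triisopropylsilyloxy)benzoate | COC(=O)c1c(OCOC)cc(O[Si](C(C)C)(C(C)C)C(C)C)c(CC=C(C)C)c1C(=O)c1c(OC)cc(C)c(Br)c1OCOC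
F4 | step 6 | 1-[3-bromo-6-methoxy-2-(methoxymethoxy)-4-methylphenyl]-2-(1H-imidazol-1-yl)ethane-1,2-dione | O=C(n1ccnc1)C(=O)c1c(OCOC)c(Br)c(C)cc1OC
F5 | step 6 | methyl 4-[3-bromo-6-methoxy-2-(methoxymethoxy)-4-methylphenyl]-3,4-dioxobutanoate | COC(=O)CC(=O)C(=O)c1c(OCOC)c(Br)c(C)cc1OC
F6 | step 13 | mono(tert-butyldimethylsilyl) ether (primary oxygen) of diol 23, racemic | CC(C)(C)[Si](C)(C)OCc1c(OCOC)cc(OCOC)c(CC=C(C)C)c1C(O)c1c(OC)cc(C)c(Br)c1OCOC
F7 | step 13 | [3-bromo-6-methoxy-2-(methoxymethoxy)-4-methylphenyl][2-(tert-butyldimethylsilyloxymethyl)-3,5-bis(methoxymethoxy)-6-(3-methylbut-2-en-1-yl)phenyl]methanone | CC(C)(C)[Si](C)(C)OCc1c(OCOC)cc(OCOC)c(CC=C(C)C)c1C(=O)c1c(OC)cc(C)c(Br)c1OCOC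
F8 | step 13 | [3-bromo-6-methoxy-2-(methoxymethoxy)-4-methylphenyl][2-(hydroxymethyl)-3,5-bis(methoxymethoxy)-6-(3-methylbut-2-en-1-yl)phenyl]methanone | OCc1c(OCOC)cc(OCOC)c(CC=C(C)C)c1C(=O)c1c(OC)cc(C)c(Br)c1OCOC
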